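## Retrosynthetic overview

1. The target is cut at the ring C-4–CH2 bond into a β-triketone core and a β-hydroxy aldehyde (cyclopentane fragment); they are joined last by reductive alkylation.
2. The six-membered core comes from a five-membered cyclopentane-1,2,4-trione and an α-diazoketone: a one-carbon ring expansion by 1,2-acyl shift inserts the acyl-bearing carbon between the vicinal carbonyls (key step).
3. The trione comes from 2-methylcyclopentane-1,3-dione and prenyl bromide; a CBS desymmetrisation fixes the quaternary centre, then α-oxygenation and oxidation follow.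
4. The cyclopentane fragment comes from hex-5-en-2-one, methyl acrylate and an isopropenylborate: cross-metathesis, then rhodium-catalysed conjugate addition with aldol ring closure sets its three stereocentres.
5. Ring order: purchased cyclopentanedione → six-membered core by ring expansion; side-chain cyclopentane by aldol closure; union of the two at the end.

Assumption: the target is drawn as one enol tautomer of a cyclic β-triketone; intermediates of this type are drawn and named in the matching tautomer.

## Route

Step 1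
Reactants: 1 2-methylcyclopentane-1,3-dione; 2 1-bromo-3-methylbut-2-ene (prenyl bromide)
Product: 3 2-methyl-2-(3-methylbut-2-en-1-yl)cyclopentane-1,3-dione
Conditions: 1 M aq. NaOH, rt, 48 h
Reagents that add atoms: none
Why: C-alkylation of the stabilised 1,3-dione enolate (SN2 on an allylic bromide) builds the prochiral quaternary carbon; no stereocentre is formed.

Step 2
Reactants: 3 2-methyl-2-(3-methylbut-2-en-1-yl)cyclopentane-1,3-dione
Product: 4 (2R,3R)-3-hydroxy-2-methyl-2-(3-methylbut-2-en-1-yl)cyclopentan-1-one
Conditions: (S)-2-methyl-CBS-oxazaborolidine (20 mol%), catecholborane (1.0 equiv), toluene, −78 °C; silica chromatography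
Reagents that add atoms: none
Why: Corey–Bakshi–Shibata reduction desymmetrises the dione: the (S)-catalyst sets the carbinol as R and hydride enters syn to the small methyl group (anti to prenyl), so the quaternary carbon becomes R; the minor (2S,3R) diastereomer is removed on silica.

Step 3
Reactants: 4 (2R,3R)-3-hydroxy-2-methyl-2-(3-methylbut-2-en-1-yl)cyclopentan-1-one
Product: 5 (2R,3R)-3,5-dihydroxy-2-methyl-2-(3-methylbut-2-en-1-yl)cyclopentan-1-one (both C-5 epimers)
Conditions: NaN(SiMe3)2 (2.3 equiv), THF, −78 °C; Davis oxaziridine (1.3 equiv); AcOH quench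
Reagents that add atoms: 2-(benzenesulfonyl)-3-phenyloxaziridine (Davis oxaziridine), O=S(=O)(c1ccccc1)N1OC1c1ccccc1
Why: Davis α-hydroxylation of the sodium enolate, which can only form at C-5, brings in the oxygen of the future vicinal dione; the new carbinol centre is erased in step 4 and the quaternary centre is not touched.

Step 4
Reactants: 5 (2R,3R)-3,5-dihydroxy-2-methyl-2-(3-methylbut-2-en-1-yl)cyclopentan-1-one
Product: 6 (5R)-2-hydroxy-5-methyl-5-(3-methylbut-2-en-1-yl)cyclopent-2-ene-1,4-dione
Conditions: Dess–Martin periodinane (2.5 equiv), CH2Cl2, 0 °C to rt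
Reagents that add atoms: none
Why: Dess–Martin oxidation of both secondary alcohols gives the cyclopentane-1,2,4-trione, which rests as its diosphenol enol; the unsymmetrical placement of the three oxygens keeps the non-epimerisable quaternary carbon stereogenic.

Step 5
Reactants: 7 (2S)-2-methylbutanoic acid
Product: 9 (3S)-1-diazo-3-methylpentan-2-one, via (2S)-2-methylbutanoyl chloride 8 (not isolated)
Conditions: (COCl)2, cat. DMF, CH2Cl2, 0 °C to rt, evaporate; CH2N2 (2.5 equiv), Et2O, 0 °C
Reagents that add atoms: diazomethane, C=[N+]=[N-]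
Why: Acid chloride formation followed by acylation of diazomethane (first stage of the Arndt–Eistert sequence); excess diazomethane takes up HCl, so no amine base, no ketene and no loss of the α-stereocentre.

Step 6
Reactants: 6 (5R)-2-hydroxy-5-methyl-5-(3-methylbut-2-en-1-yl)cyclopent-2-ene-1,4-dione; 9 (3S)-1-diazo-3-methylpentan-2-one
Product: 11 (6R)-3,5-dihydroxy-6-methyl-2-[(2S)-2-methylbutanoyl]-6-(3-methylbut-2-en-1-yl)cyclohexa-2,4-dien-1-one, via diazonium alkoxide adduct 10 (not isolated)
Conditions: Sc(OTf)3 (20 mol%), 9 (1.2 equiv), CH2Cl2, −40 °C to rt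
Reagents that add atoms: none
Why: Proposed new method: a Lewis-acid-mediated diazoketone homologation of a ketone (Büchner–Curtius–Schlotterbeck / Tiffeneau–Demjanov type) applied to a cyclopentane-1,2,4-trione, where it has not been shown; Sc(OTf)3 chelates the O=C-1/HO–C-2 pair of 6 and activates C-1 for attack by the diazo carbon of 9; the electron-rich enol carbon C-2 (the acyl group in the keto tautomer) then shifts 1,2 to the diazonium carbon with loss of N2, in preference to the hindered quaternary C-5 that is also α to the second carbonyl; the acyl-bearing carbon is thereby inserted between the vicinal carbonyls, giving the six-membered β-triketone with the quaternary stereocentre untouched; the closest known reactions are the ring expansions of isatins, acenaphthenequinone and simple cycloalkanones with diazo carbonyl compounds.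

Step 7
Reactants: 12 hex-5-en-2-one; 13 methyl acrylate
Product: 14 methyl (2E)-6-oxohept-2-enoate
Conditions: second-generation Hoveyda–Grubbs catalyst RuCl2(H2IMes)(=CH-C6H4-2-OiPr) (2 mol%), 13 (3 equiv), CH2Cl2, 40 °C
Reagents that add atoms: none
Why: Olefin cross-metathesis of a terminal alkene with an acrylate is selective for the E cross product.

Step 8
Reactants: 14 methyl (2E)-6-oxohept-2-enoate; 15 potassium trifluoro(prop-1-en-2-yl)borate
Product: 16 methyl (1S,2R,5R)-2-hydroxy-2-methyl-5-(prop-1-en-2-yl)cyclopentane-1-carboxylate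
Conditions: [Rh(cod)2]BF4 (5 mol%), (S)-BINAP (6 mol%), 15 (2 equiv), dioxane/H2O 10:1, 80 °C
Reagents that add atoms: none
Why: Rhodium-catalysed asymmetric conjugate addition (Hayashi–Miyaura type) followed by aldol closure of the resulting Z-enolate onto the methyl ketone: (S)-BINAP sends isopropenyl to the si face at C-2 of the enoate, making the carbon that bears it R, and the chelated chair-like aldol transition state puts OH cis to the ester and the ester trans to isopropenyl, so all three ring stereocentres are set.

Step 9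
Reactants: 16 methyl (1S,2R,5R)-2-hydroxy-2-methyl-5-(prop-1-en-2-yl)cyclopentane-1-carboxylate
Product: 17 (1S,2R,5R)-2-hydroxy-2-methyl-5-(prop-1-en-2-yl)cyclopentane-1-carbaldehyde
Conditions: iBu2AlH (2.3 equiv), CH2Cl2, −78 °C; aq. KNaC4H4O6 work-up
Reagents that add atoms: none
Why: Partial reduction of the ester by iBu2AlH at low temperature, with the aluminium alkoxide of the neighbouring tertiary alcohol holding the tetrahedral intermediate until work-up; the aldehyde α-centre is already in its more stable configuration (trans to isopropenyl and to methyl).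

Step 10
Reactants: 11 (6R)-3,5-dihydroxy-6-methyl-2-[(2S)-2-methylbutanoyl]-6-(3-methylbut-2-en-1-yl)cyclohexa-2,4-dien-1-one; 17 (1S,2R,5R)-2-hydroxy-2-methyl-5-(prop-1-en-2-yl)cyclopentane-1-carbaldehyde
Product: 19 (6R)-3,5-dihydroxy-4-{[(1S,2R,5R)-2-hydroxy-2-methyl-5-(prop-1-en-2-yl)cyclopentyl]methyl}-6-methyl-2-[(2S)-2-methylbutanoyl]-6-(3-methylbut-2-en-1-yl)cyclohexa-2,4-dien-1-one, via alkylidene triketone 18 (not isolated)
Conditions: Hantzsch ester (diethyl 2,6-dimethyl-1,4-dihydropyridine-3,5-dicarboxylate, 1.2 equiv), L-proline (20 mol%), CH2Cl2, rt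
Reagents that add atoms: none
Why: Three-component reductive alkylation: Knoevenagel condensation of the aldehyde with the only free ring CH of the β-triketone, then conjugate hydride transfer from the Hantzsch ester to the alkylidene intermediate; no stereocentre is made or touched.

## Compound list

1 | 2-methylcyclopentane-1,3-dione | CC1C(=O)CCC1=O | starting material
2 | 1-bromo-3-methylbut-2-ene (prenyl bromide) | CC(C)=CCBr | starting material
3 | 2-methyl-2-(3-methylbut-2-en-1-yl)cyclopentane-1,3-dione | CC(C)=CCC1(C)C(=O)CCC1=O | intermediate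
4 | (2R,3R)-3-hydroxy-2-methyl-2-(3-methylbut-2-en-1-yl)cyclopentan-1-one | O=C1CC[C@@H](O)[C@@]1(C)CC=C(C)C | intermediate
5 | (2R,3R)-3,5-dihydroxy-2-methyl-2-(3-methylbut-2-en-1-yl)cyclopentan-1-one (both C-5 epimers) | O=C1C(O)C[C@@H](O)[C@@]1(C)CC=C(C)C | intermediate
6 | (5R)-2-hydroxy-5-methyl-5-(3-methylbut-2-en-1-yl)cyclopent-2-ene-1,4-dione, the enol of (3R)-3-methyl-3-(3-methylbut-2-en-1-yl)cyclopentane-1,2,4-trione | O=C1C(O)=CC(=O)[C@@]1(C)CC=C(C)C | intermediate
7 | (2S)-2-methylbutanoic acid | CC[C@H](C)C(=O)O | starting material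
8 | (2S)-2-methylbutanoyl chloride | CC[C@H](C)C(=O)Cl | intermediate (not isolated)
9 | (3S)-1-diazo-3-methylpentan-2-one | CC[C@H](C)C(=O)C=[N+]=[N-] | intermediate
10 | diazonium alkoxide adduct: zwitterion from attack of the diazo carbon of 9 on C-1 of 6 (new centres not defined) | CC[C@H](C)C(=O)C([N+]#N)C1([O-])C(O)=CC(=O)[C@@]1(C)CC=C(C)C | intermediate (not isolated)
11 | (6R)-3,5-dihydroxy-6-methyl-2-[(2S)-2-methylbutanoyl]-6-(3-methylbut-2-en-1-yl)cyclohexa-2,4-dien-1-one | CC[C@H](C)C(=O)C1=C(O)C=C(O)[C@@](C)(CC=C(C)C)C1=O | intermediate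
12 | hex-5-en-2-one | CC(=O)CCC=C | starting material
13 | methyl acrylate | C=CC(=O)OC | starting material
14 | methyl (2E)-6-oxohept-2-enoate | COC(=O)/C=C/CCC(C)=O | intermediate
15 | potassium trifluoro(prop-1-en-2-yl)borate | [K+].C=C(C)[B-](F)(F)F | starting material
16 | methyl (1S,2R,5R)-2-hydroxy-2-methyl-5-(prop-1-en-2-yl)cyclopentane-1-carboxylate | C=C(C)[C@@H]1CC[C@@](C)(O)[C@H]1C(=O)OC | intermediate
17 | (1S,2R,5R)-2-hydroxy-2-methyl-5-(prop-1-en-2-yl)cyclopentane-1-carbaldehyde | C=C(C)[C@@H]1CC[C@@](C)(O)[C@H]1C=O | intermediate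
18 | alkylidene triketone: Knoevenagel adduct of 11 (at C-4) and 17, alkene geometry not fixed | C=C(C)[C@@H]1CC[C@@](C)(O)[C@H]1C=C1C(=O)[C@@](C)(CC=C(C)C)C(=O)C(C(=O)[C@@H](C)CC)=C1O | intermediate (not isolated)
19 | (6R)-3,5-dihydroxy-4-{[(1S,2R,5R)-2-hydroxy-2-methyl-5-(prop-1-en-2-yl)cyclopentyl]methyl}-6-methyl-2-[(2S)-2-methylbutanoyl]-6-(3-methylbut-2-en-1-yl)cyclohexa-2,4-dien-1-one | C=C(C)[C@@H]1CC[C@@](C)(O)[C@H]1CC1=C(O)[C@@](C)(CC=C(C)C)C(=O)C(C(=O)[C@@H](C)CC)=C1O | target

## Step count and risks

Total step count: 10. Longest linear sequence: 6 steps (steps 1, 2, 3, 4, 6, 10).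

Three steps most likely to fail:

**Step 6 (the proposed new ring expansion).** The risks are O-alkylation of the acidic enol of 6 by the diazoketone, attack at the wrong carbonyl, or migration of the wrong group. The fallback uses known condensation chemistry and gives up stereocontrol at the quaternary carbon, which is then recovered by separation. It sets out from prenyl bromide 2 and acid 7 and comes back at 11. Commercial 3-methylpentane-2,4-dione F1 is C-prenylated with 2 (K2CO3, acetone, reflux) to 3-methyl-3-(3-methylbut-2-en-1-yl)pentane-2,4-dione F2. Claisen condensation with dimethyl carbonate (NaH, THF, reflux) gives methyl 4-methyl-4-(3-methylbut-2-en-1-yl)-3,5-dioxohexanoate F3. Dieckmann closure (NaOMe, MeOH) gives 2-methyl-2-(3-methylbut-2-en-1-yl)cyclohexane-1,3,5-trione F4. C-acylation with 7 (DCC, DMAP, CH2Cl2; O-acylation then O-to-C acyl transfer) gives 11 together with its C-6 epimer (6S)-3,5-dihydroxy-6-methyl-2-[(2S)-2-methylbutanoyl]-6-(3-methylbut-2-en-1-yl)cyclohexa-2,4-dien-1-one F5, and the two diastereomers are separated by preparative HPLC.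

**Step 8 (conjugate addition with aldol closure).** The ester enolate may be protonated by water before it closes onto the ketone. The fallback sets out from 14 and 15 and comes back at 17, so it also replaces step 9. Ordinary protonative rhodium-catalysed conjugate addition ([Rh(cod)Cl]2, (S)-BINAP, KOH, dioxane/H2O, 60 °C) gives methyl (3R)-6-oxo-3-(prop-1-en-2-yl)heptanoate F6. LiAlH4 (THF, 0 °C) reduces ester and ketone to (3R)-3-(prop-1-en-2-yl)heptane-1,6-diol F7 (both C-6 epimers). Dess–Martin oxidation gives (3R)-6-oxo-3-(prop-1-en-2-yl)heptanal F8. L-proline (CH2Cl2, rt) closes F8 by intramolecular enamine aldol reaction to 17; reversible aldol and α-epimerisation should lead to 17 as the most stable diastereomer (aldehyde trans to isopropenyl and to methyl).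

**Step 9 (partial ester reduction).** Over-reduction to the diol or retro-aldol opening of the β-hydroxy aldehyde on work-up may occur. The fallback sets out from 16 and comes back at 17. LiAlH4 (THF, 0 °C) reduces 16 fully to (1R,2R,3R)-2-(hydroxymethyl)-1-methyl-3-(prop-1-en-2-yl)cyclopentan-1-ol F9, and TEMPO/PhI(OAc)2 (CH2Cl2, rt) oxidises only the primary alcohol to give 17; the tertiary alcohol is inert.

## Further compounds

F1 | step 6 | 3-methylpentane-2,4-dione | CC(=O)C(C)C(C)=O
F2 | step 6 | 3-methyl-3-(3-methylbut-2-en-1-yl)pentane-2,4-dione | CC(=O)C(C)(CC=C(C)C)C(C)=O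
F3 | step 6 | methyl 4-methyl-4-(3-methylbut-2-en-1-yl)-3,5-dioxohexanoate (racemic) | COC(=O)CC(=O)C(C)(CC=C(C)C)C(C)=O
F4 | step 6 | 2-methyl-2-(3-methylbut-2-en-1-yl)cyclohexane-1,3,5-trione | CC(C)=CCC1(C)C(=O)CC(=O)CC1=O
F5 | step 6 | (6S)-3,5-dihydroxy-6-methyl-2-[(2S)-2-methylbutanoyl]-6-(3-methylbut-2-en-1-yl)cyclohexa-2,4-dien-1-one | CC[C@H](C)C(=O)C1=C(O)C=C(O)[C@](C)(CC=C(C)C)C1=O
F6 | step 8 | methyl (3R)-6-oxo-3-(prop-1-en-2-yl)heptanoate | C=C(C)[C@@H](CC(=O)OC)CCC(C)=O
F7 | step 8 | (3R)-3-(prop-1-en-2-yl)heptane-1,6-diol (both C-6 epimers) | C=C(C)[C@@H](CCO)CCC(C)O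
F8 | step 8 | (3R)-6-oxo-3-(prop-1-en-2-yl)heptanal | C=C(C)[C@@H](CC=O)CCC(C)=O
F9 | step 9 | (1R,2R,3R)-2-(hydroxymethyl)-1-methyl-3-(prop-1-en-2-yl)cyclopentan-1-ol | C=C(C)[C@@H]1CC[C@@](C)(O)[C@H]1CO
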